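## Retrosynthetic overview

1. The C7–C11 bond is made last, by a nickel-catalysed alkenylation of a 7-bromo-8-ketone (both esters already in place) with isopropenylzinc bromide.
2. The bromo ketone comes from the regiodefined 8-silyl enol ether of a Diels–Alder adduct; the C14 methyl comes from the angular formyl group by tosylhydrazone reduction.
3. Ring B is formed by a [4+2] union of a ring A enal (C3 angelate and C4 methyl installed) with 1-senecioyloxy-2-silyloxybuta-1,3-diene, which sets C5, C10 (cis fusion) and C9.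
4. The ring A enal comes from palladium-catalysed formylation of a kinetic enol triflate of (2S,3R)-3-hydroxy-2-methylcyclohexanone, itself from copper-catalysed asymmetric borylation of 2-methylcyclohexenone; the diene comes from a Weinreb amide, a vinyl Grignard reagent and silylation.
5. Ring order: ring A is bought as a six-membered ring and ring B is formed in the cycloaddition. Stereocentres: C3/C4 in step 1, C5/C9/C10 in step 9, C7 in step 13.

Convention (assumed for naming): bicyclic compounds carry eremophilane numbering (C1–C10 decalin, C14 on C5, C15 = methyl on C4, C11–C13 = isopropenyl on C7); β is the face of C14; angeloyl = (2Z)-2-methylbut-2-enoyl, senecioyl = 3-methylbut-2-enoyl.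

## Route

Step 1
Reactants: 1 2-methylcyclohex-2-en-1-one
Product: 3 (2S,3R)-3-hydroxy-2-methylcyclohexan-1-one, via boryl ketone 2 (not isolated)
Conditions: B2pin2 (1.1 equiv), CuCl (5 mol%), NaOt-Bu (7 mol%), DTBM-SEGPHOS (6 mol%; ligand antipode chosen to give 3R), MeOH (2 equiv), THF, 0 °C → rt; then NaBO3·4H2O, THF/H2O, rt; trans isomer purified
Reagents that add atoms: sodium perborate, [Na+].[O-]OB=O; bis(pinacolato)diboron, CC1(C)OB(OC1(C)C)B1OC(C)(C)C(C)(C)O1 (its boron is held only in 2)
Why: Copper-catalysed asymmetric conjugate borylation: the ligand-bound Cu–Bpin species adds boron to one face of the β-carbon (sets C3 of the target), protonation of the copper enolate and epimerisation place the α-methyl trans (diequatorial, sets C4), and perborate oxidises C–B to C–OH with retention.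

Step 2
Reactants: 4 angelic acid [(2Z)-2-methylbut-2-enoic acid]
Product: 5 (2Z)-2-methylbut-2-enoic 2,4,6-trichlorobenzoic anhydride
Conditions: 2,4,6-trichlorobenzoyl chloride (1.0 equiv), Et3N (1.1 equiv), toluene, rt, 1 h; filtered, used as solution
Reagents that add atoms: 2,4,6-trichlorobenzoyl chloride, O=C(Cl)c1c(Cl)cc(Cl)cc1Cl
Why: Yamaguchi mixed-anhydride formation by O-acylation of the ammonium carboxylate at room temperature activates angelic acid without touching its Z double bond.

Step 3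
Reactants: 3 (2S,3R)-3-hydroxy-2-methylcyclohexan-1-one; 5 (2Z)-2-methylbut-2-enoic 2,4,6-trichlorobenzoic anhydride
Product: 6 (1R,2S)-2-methyl-3-oxocyclohexyl (2Z)-2-methylbut-2-enoate
Conditions: 5 (1.5 equiv), DMAP (0.3 equiv), Et3N (1.5 equiv), toluene, 0 °C → rt
Reagents that add atoms: none
Why: Yamaguchi esterification: DMAP attacks the unhindered angeloyl carbonyl of 5 (the aroyl carbonyl is shielded by two ortho chlorines) and the acylpyridinium acylates the secondary alcohol with retention, the low temperature limiting Z-to-E drift and β-elimination.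

Step 4
Reactants: 6 (1R,2S)-2-methyl-3-oxocyclohexyl (2Z)-2-methylbut-2-enoate
Product: 8 (1R,2S)-2-methyl-3-(trifluoromethylsulfonyloxy)cyclohex-3-en-1-yl (2Z)-2-methylbut-2-enoate, via lithium enolate 7 (not isolated)
Conditions: LiN(i-Pr)2 (1.1 equiv), THF, −78 °C, 45 min; then N-(5-chloropyridin-2-yl)bis(trifluoromethanesulfonyl)imide, −78 → −20 °C
Reagents that add atoms: N-(5-chloropyridin-2-yl)-1,1,1-trifluoro-N-(trifluoromethylsulfonyl)methanesulfonamide, FC(F)(F)S(=O)(=O)N(c1ccc(Cl)cn1)S(=O)(=O)C(F)(F)F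
Why: Kinetic deprotonation by the bulky amide at the unhindered CH2 (not at the methyl-bearing CH, so the β-acyloxy group is not expelled by E1cB) followed by O-triflation gives the less substituted enol triflate regioselectively.

Step 5
Reactants: 8 (1R,2S)-2-methyl-3-(trifluoromethylsulfonyloxy)cyclohex-3-en-1-yl (2Z)-2-methylbut-2-enoate; 9 carbon monoxide
Product: 10 (1R,2R)-3-formyl-2-methylcyclohex-3-en-1-yl (2Z)-2-methylbut-2-enoate
Conditions: Pd(PPh3)4 (5 mol%), CO (1 atm), Bu3SnH (1.1 equiv, syringe pump), LiCl (3 equiv), THF, 50 °C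
Reagents that add atoms: none
Why: Palladium-catalysed carbonylative reduction (formylation) of an alkenyl triflate: oxidative addition to zerovalent palladium, CO insertion, hydride transfer from tin and reductive elimination give the enal (C14 installed) without touching a stereocentre.

Step 6
Reactants: 11 2-chloro-N-methoxy-N-methylacetamide; 12 3-methylbut-2-enoic acid
Product: 14 2-[methoxy(methyl)amino]-2-oxoethyl 3-methylbut-2-enoate, via cesium senecioate 13 (not isolated)
Conditions: Cs2CO3 (0.55 equiv), NaI (0.1 equiv), DMF, rt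
Reagents that add atoms: none
Why: SN2 O-alkylation of the cesium carboxylate by the activated α-chloro amide (iodide catalysis) gives the ester and leaves the trisubstituted enoate alone.

Step 7
Reactants: 14 2-[methoxy(methyl)amino]-2-oxoethyl 3-methylbut-2-enoate; 15 vinylmagnesium bromide (CH2=CHMgBr)
Product: 17 2-oxobut-3-en-1-yl 3-methylbut-2-enoate, via magnesium hemiaminal 16 (not isolated)
Conditions: CH2=CHMgBr (1.2 equiv), THF, −78 → −20 °C; inverse quench into cold 1 M HCl
Reagents that add atoms: none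
Why: Weinreb ketone synthesis: the chelated tetrahedral adduct resists over-addition and the amide is more electrophilic than the hindered conjugated ester, while the acidic inverse quench keeps the released amine from adding to the vinyl ketone.

Step 8
Reactants: 17 2-oxobut-3-en-1-yl 3-methylbut-2-enoate
Product: 18 (1Z)-2-(tert-butyldimethylsilyloxy)buta-1,3-dien-1-yl 3-methylbut-2-enoate
Conditions: TBSOTf (1.1 equiv), Et3N (1.5 equiv), Et2O, 0 °C
Reagents that add atoms: tert-butyldimethylsilyl trifluoromethanesulfonate, CC(C)(C)[Si](C)(C)OS(=O)(=O)C(F)(F)F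
Why: Soft enolisation and O-silylation at the only enolisable position (the acyloxy-bearing CH2) gives the 2-silyloxy diene, expected as the Z enol ether with the two oxygens cis.

Step 9
Reactants: 10 (1R,2R)-3-formyl-2-methylcyclohex-3-en-1-yl (2Z)-2-methylbut-2-enoate; 18 (1Z)-2-(tert-butyldimethylsilyloxy)buta-1,3-dien-1-yl 3-methylbut-2-enoate
Product: 19 3α-angeloyloxy-8-(tert-butyldimethylsilyloxy)-4β-methyl-9β-senecioyloxy-10βH-Δ7-octalin-5β-carbaldehyde (3R,4R,5S,9R,10S)
Conditions: 18 (1.5 equiv), Me2AlCl (0.5 equiv), CH2Cl2, −78 → −30 °C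
Reagents that add atoms: none
Why: Lewis-acid-promoted Diels–Alder reaction forms ring B: the silyloxy group makes C9 the nucleophilic diene terminus, so it bonds to the enal β-carbon C10 while the unsubstituted terminus C6 bonds to hindered C5; the diene adds anti to the pseudoaxial C4 methyl to give the cis fusion with 5β-CHO and 10β-H, and the endo (formyl) transition state places the 9-senecioate β.

Step 10
Reactants: 19 3α-angeloyloxy-8-(tert-butyldimethylsilyloxy)-4β-methyl-9β-senecioyloxy-10βH-Δ7-octalin-5β-carbaldehyde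
Product: 21 3α-angeloyloxy-8-(tert-butyldimethylsilyloxy)-4β,5β-dimethyl-9β-senecioyloxy-10βH-Δ7-octalin (3R,4R,5R,9R,10S), via tosylhydrazone 20 (not isolated)
Conditions: TsNHNH2 (1.2 equiv), MgSO4, THF, 45 °C; then catecholborane (2.5 equiv), CHCl3, 0 °C; then NaOAc·3H2O, 60 °C
Reagents that add atoms: 4-methylbenzenesulfonohydrazide, Cc1ccc(cc1)S(=O)(=O)NN (its atoms are held only in 20)
Why: Caglioti–Kabalka deoxygenation: the neopentyl aldehyde condenses with tosylhydrazide, catecholborane reduces the C=N bond, and acetate-triggered loss of sulfinate gives a diazene that extrudes N2 to leave the C14 methyl, while the C8 ketone stays masked as its silyl enol ether.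

Step 11
Reactants: 21 3α-angeloyloxy-8-(tert-butyldimethylsilyloxy)-4β,5β-dimethyl-9β-senecioyloxy-10βH-Δ7-octalin
Product: 22 3α-angeloyloxy-7ξ-bromo-4β,5β-dimethyl-9β-senecioyloxy-10βH-decalin-8-one (C7 epimers)
Conditions: NBS (1.05 equiv), NaHCO3, THF, −78 → 0 °C
Reagents that add atoms: N-bromosuccinimide, BrN1C(=O)CCC1=O
Why: Electrophilic α-bromination of the regiodefined silyl enol ether (the Diels–Alder-derived 7,8-double bond) places bromine only at C7; both epimers are usable because the next step is stereoconvergent.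

Step 12
Reactants: 23 isopropenylmagnesium bromide [CH2=C(CH3)MgBr]
Product: 24 isopropenylzinc bromide [CH2=C(CH3)ZnBr]
Conditions: ZnBr2 (1.0 equiv), THF, 0 °C, 30 min; used as solution
Reagents that add atoms: zinc bromide, [Zn+2].[Br-].[Br-]
Why: Transmetalation from magnesium to zinc gives a less basic, ester-tolerant alkenylzinc halide for the Negishi coupling.

Step 13
Reactants: 22 3α-angeloyloxy-7ξ-bromo-4β,5β-dimethyl-9β-senecioyloxy-10βH-decalin-8-one; 24 isopropenylzinc bromide
Product: 25 (3R,4R,5R,7R,9R,10S)-3α-angeloyloxy-9β-senecioyloxy-10βH-eremophil-11-en-8-one (CNP0375730.2)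
Conditions: NiCl2(MeOCH2CH2OMe) (10 mol%), 2,6-bis(4,4-dimethyl-4,5-dihydrooxazol-2-yl)pyridine (13 mol%), 24 (1.6 equiv), MeOCH2CH2OMe/THF, −10 → 5 °C
Reagents that add atoms: none
Why: Proposed new method: a diastereoconvergent nickel-catalysed Negishi alkenylation of a cyclic secondary α-bromo ketone with a 1,1-disubstituted alkenylzinc halide, in which a monovalent alkenylnickel species abstracts bromine to give the planar C7 α-keto radical (erasing the C7 configuration of 22), the radical recombines with divalent alkenylnickel on the β-face (the α-face of C7 is shielded by the syn-axial C4–C5 bond of ring A) and reductive elimination from trivalent nickel forms the C7–C11 bond, giving the equatorial 7β-isopropenyl ketone without the base that would move the double bond into conjugation; the closest known reaction type is the nickel/pybox- or bis(oxazoline)-catalysed stereoconvergent Negishi arylation and alkenylzirconium alkenylation of acyclic racemic α-bromo ketones.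

## Compound list

1 | 2-methylcyclohex-2-en-1-one | CC1=CCCCC1=O | starting material
2 | (2S,3R)-2-methyl-3-(4,4,5,5-tetramethyl-1,3,2-dioxaborolan-2-yl)cyclohexan-1-one | O=C1CCC[C@@H](B2OC(C)(C)C(C)(C)O2)[C@@H]1C | intermediate (not isolated)
3 | (2S,3R)-3-hydroxy-2-methylcyclohexan-1-one | O=C1CCC[C@@H](O)[C@@H]1C | intermediate
4 | angelic acid, (2Z)-2-methylbut-2-enoic acid | C/C=C(/C)C(=O)O | starting material
5 | (2Z)-2-methylbut-2-enoic 2,4,6-trichlorobenzoic anhydride | C/C=C(/C)C(=O)OC(=O)c1c(Cl)cc(Cl)cc1Cl | intermediate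
6 | (1R,2S)-2-methyl-3-oxocyclohexyl (2Z)-2-methylbut-2-enoate | O=C1CCC[C@@H](OC(=O)/C(C)=C\C)[C@@H]1C | intermediate
7 | lithium (5R,6S)-6-methyl-5-[(2Z)-2-methylbut-2-enoyloxy]cyclohex-1-en-1-olate | [Li]OC1=CCC[C@@H](OC(=O)/C(C)=C\C)[C@@H]1C | intermediate (not isolated)
8 | (1R,2S)-2-methyl-3-(trifluoromethylsulfonyloxy)cyclohex-3-en-1-yl (2Z)-2-methylbut-2-enoate | O=S(=O)(OC1=CCC[C@@H](OC(=O)/C(C)=C\C)[C@@H]1C)C(F)(F)F | intermediate
9 | carbon monoxide | [C-]#[O+] | starting material
10 | (1R,2R)-3-formyl-2-methylcyclohex-3-en-1-yl (2Z)-2-methylbut-2-enoate | O=CC1=CCC[C@@H](OC(=O)/C(C)=C\C)[C@@H]1C | intermediate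
11 | 2-chloro-N-methoxy-N-methylacetamide | CON(C)C(=O)CCl | starting material
12 | 3-methylbut-2-enoic acid (senecioic acid) | CC(C)=CC(=O)O | starting material
13 | cesium 3-methylbut-2-enoate | [Cs+].[O-]C(=O)C=C(C)C | intermediate (not isolated)
14 | 2-[methoxy(methyl)amino]-2-oxoethyl 3-methylbut-2-enoate | CON(C)C(=O)COC(=O)C=C(C)C | intermediate
15 | vinylmagnesium bromide | C=C[Mg]Br | starting material
16 | bromomagnesium 2-[methoxy(methyl)amino]-1-(3-methylbut-2-enoyloxy)but-3-en-2-olate | C=CC(O[Mg]Br)(N(C)OC)COC(=O)C=C(C)C | intermediate (not isolated)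
17 | 2-oxobut-3-en-1-yl 3-methylbut-2-enoate | C=CC(=O)COC(=O)C=C(C)C | intermediate
18 | (1Z)-2-(tert-butyldimethylsilyloxy)buta-1,3-dien-1-yl 3-methylbut-2-enoate | C=C/C(O[Si](C)(C)C(C)(C)C)=C/OC(=O)C=C(C)C | intermediate
19 | 3α-angeloyloxy-8-(tert-butyldimethylsilyloxy)-4β-methyl-9β-senecioyloxy-10βH-Δ7-octalin-5β-carbaldehyde (3R,4R,5S,9R,10S) | O=C[C@]12CC=C(O[Si](C)(C)C(C)(C)C)[C@H](OC(=O)C=C(C)C)[C@H]1CC[C@@H](OC(=O)/C(C)=C\C)[C@@H]2C | intermediate
20 | N'-tosylhydrazone of 19 (E) | Cc1ccc(cc1)S(=O)(=O)N/N=C/[C@]12CC=C(O[Si](C)(C)C(C)(C)C)[C@H](OC(=O)C=C(C)C)[C@H]1CC[C@@H](OC(=O)/C(C)=C\C)[C@@H]2C | intermediate (not isolated)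
21 | 3α-angeloyloxy-8-(tert-butyldimethylsilyloxy)-4β,5β-dimethyl-9β-senecioyloxy-10βH-Δ7-octalin (3R,4R,5R,9R,10S) | C[C@]12CC=C(O[Si](C)(C)C(C)(C)C)[C@H](OC(=O)C=C(C)C)[C@H]1CC[C@@H](OC(=O)/C(C)=C\C)[C@@H]2C | intermediate
22 | 3α-angeloyloxy-7ξ-bromo-4β,5β-dimethyl-9β-senecioyloxy-10βH-decalin-8-one (C7 epimers) | C[C@]12CC(Br)C(=O)[C@H](OC(=O)C=C(C)C)[C@H]1CC[C@@H](OC(=O)/C(C)=C\C)[C@@H]2C | intermediate
23 | isopropenylmagnesium bromide | CC(=C)[Mg]Br | starting material
24 | isopropenylzinc bromide | CC(=C)[Zn]Br | intermediate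
25 | (3R,4R,5R,7R,9R,10S)-3α-angeloyloxy-9β-senecioyloxy-10βH-eremophil-11-en-8-one | C=C(C)[C@H]1C[C@@]2(C)[C@H](CC[C@@H](OC(=O)/C(C)=C\C)[C@@H]2C)[C@@H](OC(=O)C=C(C)C)C1=O | target

## Step count and risk

Total step count: 13. Longest linear sequence: 8 steps (1, 3, 4, 5, 9, 10, 11, 13).

Three steps most likely to fail:

**Step 13 (the proposed new coupling).** Risks are bromine–zinc exchange giving the debrominated ketone, 1,2-addition to the ketone, or slow radical capture at the hindered C7. The fallback uses known chemistry, sets out from 21 and comes back at 25. Silyl enol ether 21 is treated with acetone and TiCl4 (CH2Cl2, −78 °C, Mukaiyama aldol) to give 3α-angeloyloxy-7β-(2-hydroxypropan-2-yl)-4β,5β-dimethyl-9β-senecioyloxy-10βH-decalin-8-one F1. Burgess reagent (toluene, 50 °C) then dehydrates the tertiary alcohol to 25; the conjugated 7(11)-ene isomer formed alongside is removed by chromatography.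

**Step 9 (the cycloaddition).** The 1-acyloxy-2-silyloxy diene may react sluggishly, add to the aldehyde carbonyl or give the other regioisomer. The fallback sets out from 10 and comes back at 21; it moves the C9 oxygen from the diene to a later ketone functionalisation. Enal 10 reacts with the unsubstituted 2-(tert-butyldimethylsilyloxy)buta-1,3-diene F2 (from but-3-en-2-one, TBSOTf, Et3N) under Me2AlCl to give 3α-angeloyloxy-8-(tert-butyldimethylsilyloxy)-4β-methyl-10βH-Δ7-octalin-5β-carbaldehyde F3. Its tosylhydrazone F4 is reduced with catecholborane and NaOAc·3H2O to 3α-angeloyloxy-8-(tert-butyldimethylsilyloxy)-4β,5β-dimethyl-10βH-Δ7-octalin F5. HF·pyridine (THF, 0 °C) gives 3α-angeloyloxy-4β,5β-dimethyl-10βH-decalin-8-one F6. PhNMe3Br3 (THF, 0 °C) brominates this cis-fused ketone through its preferred enol towards the ring fusion to give 3α-angeloyloxy-9ξ-bromo-4β,5β-dimethyl-10βH-decalin-8-one F7. Cesium 3-methylbut-2-enoate 13 in DMF displaces bromide, and α-epimerisation funnels the product to the equatorial ester 3α-angeloyloxy-4β,5β-dimethyl-9β-senecioyloxy-10βH-decalin-8-one F8. LiN(SiMe3)2 and TBSCl (THF, −78 °C) then enolise kinetically at the C7 methylene to return 21.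

**Step 1 (the asymmetric borylation).** The α-substituted enone may give low turnover or low ee. The fallback sets out from 1 and comes back at 3. (R)-2-methyl-CBS-oxazaborolidine (10 mol%) with BH3·SMe2 gives (1S)-2-methylcyclohex-2-en-1-ol F9. VO(acac)2 and t-BuOOH give the hydroxyl-directed syn epoxide (1S,2S,6R)-1-methyl-7-oxabicyclo[4.1.0]heptan-2-ol F10. Dess–Martin periodinane gives (1R,6R)-1-methyl-7-oxabicyclo[4.1.0]heptan-2-one F11. SmI2 (THF/MeOH, −78 °C) cleaves the α C–O bond, and protonation with equilibration gives trans-3.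

Further compounds
F1 | step 13 | 3α-angeloyloxy-7β-(2-hydroxypropan-2-yl)-4β,5β-dimethyl-9β-senecioyloxy-10βH-decalin-8-one | C[C@]12C[C@H](C(C)(C)O)C(=O)[C@H](OC(=O)C=C(C)C)[C@H]1CC[C@@H](OC(=O)/C(C)=C\C)[C@@H]2C
F2 | step 9 | 2-(tert-butyldimethylsilyloxy)buta-1,3-diene | C=CC(=C)O[Si](C)(C)C(C)(C)C
F3 | step 9 | 3α-angeloyloxy-8-(tert-butyldimethylsilyloxy)-4β-methyl-10βH-Δ7-octalin-5β-carbaldehyde | O=C[C@]12CC=C(O[Si](C)(C)C(C)(C)C)C[C@H]1CC[C@@H](OC(=O)/C(C)=C\C)[C@@H]2C
F4 | step 9 | N'-tosylhydrazone of F3 (E) | Cc1ccc(cc1)S(=O)(=O)N/N=C/[C@]12CC=C(O[Si](C)(C)C(C)(C)C)C[C@H]1CC[C@@H](OC(=O)/C(C)=C\C)[C@@H]2C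
F5 | step 9 | 3α-angeloyloxy-8-(tert-butyldimethylsilyloxy)-4β,5β-dimethyl-10βH-Δ7-octalin | C[C@]12CC=C(O[Si](C)(C)C(C)(C)C)C[C@H]1CC[C@@H](OC(=O)/C(C)=C\C)[C@@H]2C
F6 | step 9 | 3α-angeloyloxy-4β,5β-dimethyl-10βH-decalin-8-one | C[C@]12CCC(=O)C[C@H]1CC[C@@H](OC(=O)/C(C)=C\C)[C@@H]2C
F7 | step 9 | 3α-angeloyloxy-9ξ-bromo-4β,5β-dimethyl-10βH-decalin-8-one | C[C@]12CCC(=O)C(Br)[C@H]1CC[C@@H](OC(=O)/C(C)=C\C)[C@@H]2C
F8 | step 9 | 3α-angeloyloxy-4β,5β-dimethyl-9β-senecioyloxy-10βH-decalin-8-one | C[C@]12CCC(=O)[C@H](OC(=O)C=C(C)C)[C@H]1CC[C@@H](OC(=O)/C(C)=C\C)[C@@H]2C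
F9 | step 1 | (1S)-2-methylcyclohex-2-en-1-ol | O[C@H]1CCCC=C1C
F10 | step 1 | (1S,2S,6R)-1-methyl-7-oxabicyclo[4.1.0]heptan-2-ol | O[C@H]1CCC[C@H]2O[C@@]12C
F11 | step 1 | (1R,6R)-1-methyl-7-oxabicyclo[4.1.0]heptan-2-one | O=C1CCC[C@H]2O[C@@]12C
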